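**Strategy.** The cis-fused methylidene-butyrolactone/cycloheptene core (cyclohepta[b]furan-2-one numbering) is cut at the ring-fusion bond C3a–C8a and at the ring alkene C4=C5. This splits the seven-membered ring into a five-carbon arc C5–C8a, made as an isopropenyl aldehyde carrying C6, C7 and the side-chain carbinol, and a two-carbon unit C3a–C4 delivered with the lactone carbons as a pentadienylboronate. The key step exploits the O–C8a–C3a–C(=CH2)–C=O array of the lactone as a 2-(alkoxycarbonyl)allylboration retron whose C3a vinyl group (C4) sits next to the C5 isopropenyl group: in one flask a chiral-acid-controlled allylboration forms C3a–C8a with both stereocentres, lactonisation follows, and ring-closing metathesis forms C4=C5.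

Key step: step 11

Numbering: O1, C2 (lactone C=O), C3 (methylidene-bearing), C3a and C8a (ring fusion), C4=C5 (ring alkene), C6 (side-chain carbon), C7 (methyl-bearing), C8 (ring CH2).

Assumption: half-ester 1 is taken as a catalogue compound, and (S)-TRIP is assigned as the Si-face-selective acid by analogy to simple pinacol allyl- and crotylboronates; if the sense proves opposite, its antipode is used.

**Route**

Step 1
Reactants: 1 (3S)-5-methoxy-3-methyl-5-oxopentanoic acid; 2 (4R)-4-benzyl-1,3-oxazolidin-2-one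
Product: 4 methyl (3S)-5-[(4R)-4-benzyl-2-oxo-1,3-oxazolidin-3-yl]-3-methyl-5-oxopentanoate, via mixed pivalic anhydride 3 (not isolated)
Conditions: PivCl, Et3N, THF, −20 °C; then 2, LiCl, −20 °C → rt
Reagents that add atoms: none
Why: N-acylation of the oxazolidinone through the mixed pivalic anhydride uses only the free acid terminus of 1, so the methyl ester and the C3 stereocentre are carried through unchanged.

Step 2
Reactants: 4 methyl (3S)-5-[(4R)-4-benzyl-2-oxo-1,3-oxazolidin-3-yl]-3-methyl-5-oxopentanoate; 5 3-{[tert-butyl(dimethyl)silyl]oxy}propanal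
Product: 7 methyl (3R,4R,5S)-4-{[(4R)-4-benzyl-2-oxo-1,3-oxazolidin-3-yl]carbonyl}-7-{[tert-butyl(dimethyl)silyl]oxy}-5-hydroxy-3-methylheptanoate, via Z-dibutylboron enolate 6 (not isolated)
Conditions: n-Bu2BOTf, i-Pr2NEt, CH2Cl2, 0 °C; then 5, −78 → 0 °C; H2O2, MeOH, pH 7 buffer
Reagents that add atoms: none
Why: Evans syn-aldol reaction, in which soft enolisation gives only the Z-boron enolate of the imide (the methyl ester is not enolised) and the Zimmerman–Traxler chair with the (R)-benzyl auxiliary sets C4 (R) and C5 (S) under reagent control, overriding the C3 methyl centre.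

Step 3
Reactants: 7 methyl (3R,4R,5S)-4-{[(4R)-4-benzyl-2-oxo-1,3-oxazolidin-3-yl]carbonyl}-7-{[tert-butyl(dimethyl)silyl]oxy}-5-hydroxy-3-methylheptanoate
Product: 8 methyl (3R,4R,5S)-4-{[(4R)-4-benzyl-2-oxo-1,3-oxazolidin-3-yl]carbonyl}-5,7-bis{[tert-butyl(dimethyl)silyl]oxy}-3-methylheptanoate
Conditions: TBSOTf, 2,6-lutidine, CH2Cl2, −78 → 0 °C
Reagents that add atoms: tert-butyldimethylsilyl triflate CC(C)(C)[Si](C)(C)OS(=O)(=O)C(F)(F)F
Why: Silyl triflate/lutidine silylation of the hindered secondary carbinol, which also blocks retro-aldol cleavage and δ-lactonisation onto the methyl ester.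

Step 4
Reactants: 8 methyl (3R,4R,5S)-4-{[(4R)-4-benzyl-2-oxo-1,3-oxazolidin-3-yl]carbonyl}-5,7-bis{[tert-butyl(dimethyl)silyl]oxy}-3-methylheptanoate
Product: 9 methyl (3R,4R,5S)-5,7-bis{[tert-butyl(dimethyl)silyl]oxy}-4-[(ethylsulfanyl)carbonyl]-3-methylheptanoate
Conditions: EtSH, n-BuLi, THF, 0 °C
Reagents that add atoms: ethanethiol CCS
Why: Thiolate transacylation attacks the exocyclic imide carbonyl of the hindered silylated aldol adduct, spares the methyl ester and is too weakly basic to epimerise C4.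

Step 5
Reactants: 9 methyl (3R,4R,5S)-5,7-bis{[tert-butyl(dimethyl)silyl]oxy}-4-[(ethylsulfanyl)carbonyl]-3-methylheptanoate
Product: 10 methyl (3R,4R,5S)-4-acetyl-5,7-bis{[tert-butyl(dimethyl)silyl]oxy}-3-methylheptanoate
Conditions: Me2CuLi, Et2O, −78 → −40 °C
Reagents that add atoms: lithium dimethylcuprate [Li+].C[Cu-]C
Why: Gilman cuprate acylation, in which a thioester gives the ketone without over-addition at low temperature while the methyl ester and silyl ethers are inert.

Step 6
Reactants: 10 methyl (3R,4R,5S)-4-acetyl-5,7-bis{[tert-butyl(dimethyl)silyl]oxy}-3-methylheptanoate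
Product: 11 methyl (3R,4S,5S)-5,7-bis{[tert-butyl(dimethyl)silyl]oxy}-3-methyl-4-(prop-1-en-2-yl)heptanoate
Conditions: Zn, CH2Br2, TiCl4, THF, CH2Cl2, 0 °C → rt
Reagents that add atoms: dibromomethane BrCBr
Why: Takai–Lombardo methylenation, a non-basic reagent that methylenates ketones but not esters and should neither epimerise the α-stereocentre nor eliminate the β-silyloxy group.

Step 7
Reactants: 11 methyl (3R,4S,5S)-5,7-bis{[tert-butyl(dimethyl)silyl]oxy}-3-methyl-4-(prop-1-en-2-yl)heptanoate
Product: 12 (3R,4S,5S)-5,7-bis{[tert-butyl(dimethyl)silyl]oxy}-3-methyl-4-(prop-1-en-2-yl)heptanal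
Conditions: i-Bu2AlH, CH2Cl2, −78 °C; Rochelle salt work-up
Reagents that add atoms: none
Why: Partial hydride reduction of the methyl ester through the low-temperature-stable aluminium hemiacetal, with the isolated alkene and silyl ethers untouched.

Step 8
Reactants: 13 prop-2-enal; 14 methyl prop-2-enoate
Product: 15 methyl 3-hydroxy-2-methylidenepent-4-enoate (racemic)
Conditions: DABCO (20 mol %), excess 14, rt
Reagents that add atoms: none
Why: Morita–Baylis–Hillman reaction with the acrylate as amine-activated donor and acrolein as the aldehyde (excess acrylate suppresses acrolein self-coupling); the racemic carbinol centre is destroyed in step 10.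

Step 9
Reactants: 15 methyl 3-hydroxy-2-methylidenepent-4-enoate
Product: 16 methyl 3-(acetyloxy)-2-methylidenepent-4-enoate (racemic)
Conditions: Ac2O, pyridine, DMAP (cat.), CH2Cl2, 0 °C
Reagents that add atoms: acetic anhydride CC(=O)OC(C)=O
Why: Nucleophile-catalysed O-acetylation that turns the allylic hydroxyl into a leaving group.

Step 10
Reactants: 16 methyl 3-(acetyloxy)-2-methylidenepent-4-enoate
Product: 17 methyl (2E)-2-[(4,4,5,5-tetramethyl-1,3,2-dioxaborolan-2-yl)methyl]penta-2,4-dienoate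
Conditions: B2pin2, CuCl (5 mol %), Xantphos (5 mol %), KOt-Bu (10 mol %), THF, 0 °C → rt
Reagents that add atoms: bis(pinacolato)diboron CC1(C)OB(OC1(C)C)B1OC(C)(C)C(C)(C)O1
Why: Copper-catalysed SN2' borylation (borylcopper conjugate addition to the acrylate, then β-acetoxy elimination), expected to give the trisubstituted alkene with the vinyl group trans to the ester, i.e. the E-boronate.

Step 11
Reactants: 12 (3R,4S,5S)-5,7-bis{[tert-butyl(dimethyl)silyl]oxy}-3-methyl-4-(prop-1-en-2-yl)heptanal; 17 methyl (2E)-2-[(4,4,5,5-tetramethyl-1,3,2-dioxaborolan-2-yl)methyl]penta-2,4-dienoate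
Product: 20 (3aR,6S,7R,8aR)-6-[(1S)-1,3-bis{[tert-butyl(dimethyl)silyl]oxy}propyl]-5,7-dimethyl-3-methylidene-3,3a,6,7,8,8a-hexahydro-2H-cyclohepta[b]furan-2-one, via homoallylic pinacol borate 18 (not isolated), via monocyclic lactone triene 19 (not isolated)
Conditions: (S)-TRIP [(S)-3,3'-bis(2,4,6-triisopropylphenyl)-1,1'-binaphthyl-2,2'-diyl hydrogen phosphate] (10 mol %), 4 Å MS, PhMe, −30 °C → rt; then second-generation Hoveyda–Grubbs catalyst RuCl2(H2IMes)(=CH-C6H4-2-O-i-Pr) (5 mol %), PhMe (5 mM), 80 °C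
Reagents that add atoms: none
Why: The chiral phosphoric acid activates the pinacol boronate and the allyl group is transferred from the γ-carbon of 17 through a closed six-membered chair, forming C3a–C8a with transposition of the alkene to the exocyclic methylidene; the closest known reactions are the Brønsted-acid-catalysed 2-(alkoxycarbonyl)allylboration/lactonisation of aldehydes and the chiral-phosphoric-acid-catalysed allylboration with pinacol crotylboronates, followed by ring-closing metathesis. C8a (R) is set by the catalyst, the (S)-acid being expected to deliver the allyl unit to the Si face of 12 and to override the remote C7 methyl centre, while C3a (R) follows from the E-boronate geometry, which places the vinyl group axial in the chair and gives the syn adduct 18. On warming, the borate oxygen closes the γ-lactone by acid-catalysed 5-exo-trig acyl substitution on the methyl ester (19, cis-4,5-disubstituted), and the ruthenium alkylidene formed at the C3a vinyl group closes the cycloheptene by seven-membered ring-closing metathesis onto the isopropenyl group, creating the trisubstituted C4=C5 alkene. The step needs γ- rather than ε-attack of the pentadienylboronate (secured by the six-membered transition state), a negligible uncatalysed background (the ester-bearing boronate should be unreactive without acid at low temperature) and metathesis of the vinyl with the isopropenyl group rather than with the acrylate methylidene (that pairing could only give a three-membered ring or a tetrasubstituted alkene). The cis relationship in 19 places both olefins on the same face of the lactone, which is what lets the cycloheptene close.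

Step 12
Reactants: 20 (3aR,6S,7R,8aR)-6-[(1S)-1,3-bis{[tert-butyl(dimethyl)silyl]oxy}propyl]-5,7-dimethyl-3-methylidene-3,3a,6,7,8,8a-hexahydro-2H-cyclohepta[b]furan-2-one
Product: 21 (3aR,6S,7R,8aR)-6-[(1S)-1,3-dihydroxypropyl]-5,7-dimethyl-3-methylidene-3,3a,6,7,8,8a-hexahydro-2H-cyclohepta[b]furan-2-one
Conditions: HF·pyridine, pyridine, THF, 0 °C → rt
Reagents that add atoms: none
Why: Buffered fluoride desilylation removes both silyl ethers under non-basic conditions that should spare the methylidene lactone and the doubly allylic C3a–H.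

Step 13
Reactants: 21 (3aR,6S,7R,8aR)-6-[(1S)-1,3-dihydroxypropyl]-5,7-dimethyl-3-methylidene-3,3a,6,7,8,8a-hexahydro-2H-cyclohepta[b]furan-2-one
Product: 22 (3S)-3-[(3aR,6S,7R,8aR)-5,7-dimethyl-3-methylidene-2-oxo-3,3a,6,7,8,8a-hexahydro-2H-cyclohepta[b]furan-6-yl]-3-hydroxypropyl acetate
Conditions: AcCl, 2,4,6-collidine, CH2Cl2, −78 °C
Reagents that add atoms: acetyl chloride CC(=O)Cl
Why: Kinetically selective acylation of the primary over the hindered secondary hydroxyl at low temperature with a weak, hindered base that should not promote acetyl migration.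

Step 14
Reactants: 22 (3S)-3-[(3aR,6S,7R,8aR)-5,7-dimethyl-3-methylidene-2-oxo-3,3a,6,7,8,8a-hexahydro-2H-cyclohepta[b]furan-6-yl]-3-hydroxypropyl acetate; 23 (2Z)-2-methylbut-2-enoic acid (angelic acid)
Product: 25 (1S)-3-(acetyloxy)-1-[(3aR,6S,7R,8aR)-5,7-dimethyl-3-methylidene-2-oxo-3,3a,6,7,8,8a-hexahydro-2H-cyclohepta[b]furan-6-yl]propyl (2Z)-2-methylbut-2-enoate, via mixed trichlorobenzoic anhydride 24 (not isolated)
Conditions: 2,4,6-trichlorobenzoyl chloride, Et3N, PhMe, rt; then 22, 75 °C
Reagents that add atoms: none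
Why: Yamaguchi-type esterification through the mixed aryl anhydride, run without DMAP so that addition–elimination isomerisation of the angelate to the tiglate is suppressed.

**Compound list**

1 | (3S)-5-methoxy-3-methyl-5-oxopentanoic acid | COC(=O)C[C@@H](C)CC(=O)O | starting material
2 | (4R)-4-benzyl-1,3-oxazolidin-2-one | O=C1N[C@H](Cc2ccccc2)CO1 | starting material
3 | (3R)-5-methoxy-3-methyl-5-oxopentanoic pivalic anhydride | COC(=O)C[C@@H](C)CC(=O)OC(=O)C(C)(C)C | intermediate
4 | methyl (3S)-5-[(4R)-4-benzyl-2-oxo-1,3-oxazolidin-3-yl]-3-methyl-5-oxopentanoate | COC(=O)C[C@@H](C)CC(=O)N1[C@H](Cc2ccccc2)COC1=O | intermediate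
5 | 3-{[tert-butyl(dimethyl)silyl]oxy}propanal | O=CCCO[Si](C)(C)C(C)(C)C | starting material
6 | Z-dibutylboron enolate of imide 4 | COC(=O)C[C@@H](C)/C=C(\OB(CCCC)CCCC)N1[C@H](Cc2ccccc2)COC1=O | intermediate
7 | methyl (3R,4R,5S)-4-{[(4R)-4-benzyl-2-oxo-1,3-oxazolidin-3-yl]carbonyl}-7-{[tert-butyl(dimethyl)silyl]oxy}-5-hydroxy-3-methylheptanoate | COC(=O)C[C@@H](C)[C@H]([C@H](CCO[Si](C)(C)C(C)(C)C)O)C(=O)N1[C@H](Cc2ccccc2)COC1=O | intermediate
8 | methyl (3R,4R,5S)-4-{[(4R)-4-benzyl-2-oxo-1,3-oxazolidin-3-yl]carbonyl}-5,7-bis{[tert-butyl(dimethyl)silyl]oxy}-3-methylheptanoate | COC(=O)C[C@@H](C)[C@H]([C@H](CCO[Si](C)(C)C(C)(C)C)O[Si](C)(C)C(C)(C)C)C(=O)N1[C@H](Cc2ccccc2)COC1=O | intermediate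
9 | methyl (3R,4R,5S)-5,7-bis{[tert-butyl(dimethyl)silyl]oxy}-4-[(ethylsulfanyl)carbonyl]-3-methylheptanoate | COC(=O)C[C@@H](C)[C@H]([C@H](CCO[Si](C)(C)C(C)(C)C)O[Si](C)(C)C(C)(C)C)C(=O)SCC | intermediate
10 | methyl (3R,4R,5S)-4-acetyl-5,7-bis{[tert-butyl(dimethyl)silyl]oxy}-3-methylheptanoate | COC(=O)C[C@@H](C)[C@H]([C@H](CCO[Si](C)(C)C(C)(C)C)O[Si](C)(C)C(C)(C)C)C(C)=O | intermediate
11 | methyl (3R,4S,5S)-5,7-bis{[tert-butyl(dimethyl)silyl]oxy}-3-methyl-4-(prop-1-en-2-yl)heptanoate | COC(=O)C[C@@H](C)[C@H]([C@H](CCO[Si](C)(C)C(C)(C)C)O[Si](C)(C)C(C)(C)C)C(C)=C | intermediate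
12 | (3R,4S,5S)-5,7-bis{[tert-butyl(dimethyl)silyl]oxy}-3-methyl-4-(prop-1-en-2-yl)heptanal | O=CC[C@@H](C)[C@H]([C@H](CCO[Si](C)(C)C(C)(C)C)O[Si](C)(C)C(C)(C)C)C(C)=C | intermediate
13 | prop-2-enal (acrolein) | C=CC=O | starting material
14 | methyl prop-2-enoate (methyl acrylate) | C=CC(=O)OC | starting material
15 | methyl 3-hydroxy-2-methylidenepent-4-enoate (racemic) | C=CC(O)C(=C)C(=O)OC | intermediate
16 | methyl 3-(acetyloxy)-2-methylidenepent-4-enoate (racemic) | C=CC(OC(C)=O)C(=C)C(=O)OC | intermediate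
17 | methyl (2E)-2-[(4,4,5,5-tetramethyl-1,3,2-dioxaborolan-2-yl)methyl]penta-2,4-dienoate | COC(=O)/C(CB1OC(C)(C)C(C)(C)O1)=C/C=C | intermediate
18 | methyl (3R,4R,6R,7S,8S)-8,10-bis{[tert-butyl(dimethyl)silyl]oxy}-3-ethenyl-6-methyl-2-methylidene-7-(prop-1-en-2-yl)-4-[(4,4,5,5-tetramethyl-1,3,2-dioxaborolan-2-yl)oxy]decanoate | COC(=O)C(=C)[C@@H](C=C)[C@H](OB1OC(C)(C)C(C)(C)O1)C[C@@H](C)[C@H]([C@H](CCO[Si](C)(C)C(C)(C)C)O[Si](C)(C)C(C)(C)C)C(C)=C | intermediate
19 | (4R,5R)-5-[(2R,3S,4S)-4,6-bis{[tert-butyl(dimethyl)silyl]oxy}-2-methyl-3-(prop-1-en-2-yl)hexyl]-4-ethenyl-3-methylideneoxolan-2-one | C=C1C(=O)O[C@H](C[C@@H](C)[C@H]([C@H](CCO[Si](C)(C)C(C)(C)C)O[Si](C)(C)C(C)(C)C)C(C)=C)[C@@H]1C=C | intermediate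
20 | (3aR,6S,7R,8aR)-6-[(1S)-1,3-bis{[tert-butyl(dimethyl)silyl]oxy}propyl]-5,7-dimethyl-3-methylidene-3,3a,6,7,8,8a-hexahydro-2H-cyclohepta[b]furan-2-one | C=C1C(=O)O[C@@H]2C[C@@H](C)[C@H]([C@H](CCO[Si](C)(C)C(C)(C)C)O[Si](C)(C)C(C)(C)C)C(C)=C[C@H]12 | intermediate
21 | (3aR,6S,7R,8aR)-6-[(1S)-1,3-dihydroxypropyl]-5,7-dimethyl-3-methylidene-3,3a,6,7,8,8a-hexahydro-2H-cyclohepta[b]furan-2-one | C=C1C(=O)O[C@@H]2C[C@@H](C)[C@H]([C@H](CCO)O)C(C)=C[C@H]12 | intermediate
22 | (3S)-3-[(3aR,6S,7R,8aR)-5,7-dimethyl-3-methylidene-2-oxo-3,3a,6,7,8,8a-hexahydro-2H-cyclohepta[b]furan-6-yl]-3-hydroxypropyl acetate | C=C1C(=O)O[C@@H]2C[C@@H](C)[C@H]([C@H](CCOC(C)=O)O)C(C)=C[C@H]12 | intermediate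
23 | (2Z)-2-methylbut-2-enoic acid (angelic acid) | C/C=C(/C)C(=O)O | starting material
24 | (2Z)-2-methylbut-2-enoic 2,4,6-trichlorobenzoic anhydride | C/C=C(/C)C(=O)OC(=O)c1c(Cl)cc(Cl)cc1Cl | intermediate
25 | (1S)-3-(acetyloxy)-1-[(3aR,6S,7R,8aR)-5,7-dimethyl-3-methylidene-2-oxo-3,3a,6,7,8,8a-hexahydro-2H-cyclohepta[b]furan-6-yl]propyl (2Z)-2-methylbut-2-enoate | C=C1C(=O)O[C@@H]2C[C@@H](C)[C@H]([C@H](CCOC(C)=O)OC(=O)/C(C)=C\C)C(C)=C[C@H]12 | target

**Step count and risks**

Total steps: 14. Longest linear sequence: 11 steps (steps 1–7 and 11–14, from 1 to 25).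

Steps most likely to fail:

Step 11. The acid-catalysed allyl transfer from the ester-deactivated dienylboronate may be slow or may give poor facial control at C8a, and closure of the hindered trisubstituted cycloheptene may stall in the one-flask format. The fallback is a stepwise Barbier route using known chemistry. It sets out from 12 and from 15, which aqueous HBr/H2SO4 should convert into methyl (2Z)-2-(bromomethyl)penta-2,4-dienoate F1. Indium powder (In) in THF/H2O should couple 12 with F1 through a chelated cyclic transition state to the syn hydroxy ester methyl (3R,4R,6R,7S,8S)-8,10-bis{[tert-butyl(dimethyl)silyl]oxy}-3-ethenyl-4-hydroxy-6-methyl-2-methylidene-7-(prop-1-en-2-yl)decanoate F2. This coupling has no facial control, so the C3a,C8a-epimeric syn isomer would have to be removed by chromatography. TsOH-catalysed lactonisation would then give 19 as an isolated compound. A separate ring-closing metathesis with second-generation Grubbs catalyst RuCl2(H2IMes)(PCy3)(=CHPh) in refluxing CH2Cl2 returns to the route at 20.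

Step 14. Acylation of the hindered secondary carbinol may be slow enough for Z-to-E isomerisation of the activated angelate, and the amine at 75 °C may cause acetyl migration or migration of the lactone double bond. The fallback builds the Z-alkene in place. From 22, DCC/DMAP esterification with 2-[bis(2,2,2-trifluoroethoxy)phosphoryl]propanoic acid should give (1S)-3-(acetyloxy)-1-[(3aR,6S,7R,8aR)-5,7-dimethyl-3-methylidene-2-oxo-3,3a,6,7,8,8a-hexahydro-2H-cyclohepta[b]furan-6-yl]propyl 2-[bis(2,2,2-trifluoroethoxy)phosphoryl]propanoate F3. Still–Gennari olefination of F3 (KN(SiMe3)2, 18-crown-6, acetaldehyde, THF, −78 °C) returns to the route at 25.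

Step 6. Methylenation of the hindered α-branched ketone may be incomplete, or the Lewis-acidic reagent may cause loss of the β-silyloxy group. The fallback is a two-stage Peterson olefination. From 10, Me3SiCH2Li/CeCl3 (THF, −78 °C) should add to the ketone in preference to the ester to give methyl (3R,4R,5S)-5,7-bis{[tert-butyl(dimethyl)silyl]oxy}-4-[2-hydroxy-1-(trimethylsilyl)propan-2-yl]-3-methylheptanoate F4 (carbinol epimers). Mild acid (PPTS, CH2Cl2) should then induce anti-elimination and return to the route at 11.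

**Further compounds**

F1 | step 11 | methyl (2Z)-2-(bromomethyl)penta-2,4-dienoate | COC(=O)/C(CBr)=C/C=C
F2 | step 11 | methyl (3R,4R,6R,7S,8S)-8,10-bis{[tert-butyl(dimethyl)silyl]oxy}-3-ethenyl-4-hydroxy-6-methyl-2-methylidene-7-(prop-1-en-2-yl)decanoate | COC(=O)C(=C)[C@@H](C=C)[C@H](O)C[C@@H](C)[C@H]([C@H](CCO[Si](C)(C)C(C)(C)C)O[Si](C)(C)C(C)(C)C)C(C)=C
F3 | step 14 | (1S)-3-(acetyloxy)-1-[(3aR,6S,7R,8aR)-5,7-dimethyl-3-methylidene-2-oxo-3,3a,6,7,8,8a-hexahydro-2H-cyclohepta[b]furan-6-yl]propyl 2-[bis(2,2,2-trifluoroethoxy)phosphoryl]propanoate | C=C1C(=O)O[C@@H]2C[C@@H](C)[C@H]([C@H](CCOC(C)=O)OC(=O)C(C)P(=O)(OCC(F)(F)F)OCC(F)(F)F)C(C)=C[C@H]12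
F4 | step 6 | methyl (3R,4R,5S)-5,7-bis{[tert-butyl(dimethyl)silyl]oxy}-4-[2-hydroxy-1-(trimethylsilyl)propan-2-yl]-3-methylheptanoate | COC(=O)C[C@@H](C)[C@H]([C@H](CCO[Si](C)(C)C(C)(C)C)O[Si](C)(C)C(C)(C)C)C(C)(O)C[Si](C)(C)C
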